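**Retrosynthetic overview**
- Last disconnection: the aryl C5–OMe bond of the target (5,7,8,3',4'-pentamethoxyflavone), made by pyranone-carbonyl-directed C–H methoxylation of 7,8,3',4'-tetramethoxyflavone.
- Ring C: the O1–C2 bond, made by oxidative oxa-Michael cyclisation of a 2'-hydroxychalcone.
- Chalcone: the enone C=C bond, made by Claisen–Schmidt condensation of 2'-hydroxy-3',4'-dimethoxyacetophenone with veratraldehyde.
- Ring order: rings A and B are bought; ring C is the only ring formed (step 2); the 5-oxygen goes on last (step 3).

Assumption: the target has no stereocentre (it is achiral), so there is no enantiomer to select and the route makes the single constitution drawn; 1 and 2 are taken as catalogue compounds.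

**Step 1**
Reactants: 1 1-(2-hydroxy-3,4-dimethoxyphenyl)ethan-1-one (2'-hydroxy-3',4'-dimethoxyacetophenone); 2 3,4-dimethoxybenzaldehyde (veratraldehyde)
Product: 4 (E)-1-(2-hydroxy-3,4-dimethoxyphenyl)-3-(3,4-dimethoxyphenyl)prop-2-en-1-one, via racemic aldol adduct 3 (not isolated)
Conditions: KOH (50% aq., 5 equiv), EtOH, 0 °C to rt, 24 h; then 1 M HCl
Reagents that add atoms: none
Why: Claisen–Schmidt (crossed aldol) condensation, in which the enolate of methyl ketone 1 adds to the non-enolisable aldehyde 2 and aldol 3 loses water by E1cB to the conjugated enone, whose (E) geometry is the thermodynamic outcome and in which no stereocentre survives.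

**Step 2**
Reactants: 4 (E)-1-(2-hydroxy-3,4-dimethoxyphenyl)-3-(3,4-dimethoxyphenyl)prop-2-en-1-one
Product: 6 2-(3,4-dimethoxyphenyl)-7,8-dimethoxy-4H-chromen-4-one (7,8,3',4'-tetramethoxyflavone), via racemic flavanone 5 (not isolated)
Conditions: I2 (10 mol %), DMSO, 130 °C, 3 h
Reagents that add atoms: none
Why: Iodine/DMSO oxidative cyclisation of a 2'-hydroxychalcone, in which the phenol adds to the enone (intramolecular oxa-Michael addition) to close ring C as flavanone 5, which iodine dehydrogenates to the flavone while DMSO reoxidises the HI to I2, so the transient C2 stereocentre of 5 is erased.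

**Step 3**
Reactants: 6 2-(3,4-dimethoxyphenyl)-7,8-dimethoxy-4H-chromen-4-one
Product: 7 2-(3,4-dimethoxyphenyl)-5,7,8-trimethoxy-4H-chromen-4-one (isosinensetin)
Conditions: [RuCl2(p-cymene)]2 (5 mol %), AgSbF6 (20 mol %), MesCO2H (30 mol %), PhI(OAc)2 (2 equiv), MeOH/DCE 1:4, 60 °C
Reagents that add atoms: methanol, CO
Why: Proposed new method: the pyranone carbonyl (a vinylogous ester and the most Lewis-basic site of 6) binds the cationic divalent ruthenium carboxylate and steers carboxylate-assisted C–H ruthenation to the peri C5–H, the only C–H that can close a five-membered metallacycle (C3–H would need a four-membered ring, ring B has no chelating handle, and no peri C–H remains afterwards, so one methoxy group is the limit); PhI(OMe)2, formed in the flask from PhI(OAc)2 and methanol, then oxidises the catalyst-bound aryl to a coordinatively saturated tetravalent ruthenium aryl methoxide, from which C–O reductive elimination should outrun β-hydride loss and release 7 with divalent ruthenium; the closest known reaction types are the ruthenium-catalysed carbonyl-directed C5–H hydroxylation of flavones with PhI(OCOCF3)2 in CF3CO2H/(CF3CO)2O and the palladium-catalysed nitrogen-directed C–H methoxylation of arenes with PhI(OAc)2 in methanol, whereas methoxide transfer under a weakly coordinating carbonyl group on ruthenium has, to my knowledge, not been described.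

**Compound list**
1 | 1-(2-hydroxy-3,4-dimethoxyphenyl)ethan-1-one | CC(=O)c1ccc(OC)c(OC)c1O | starting material
2 | 3,4-dimethoxybenzaldehyde | COc1ccc(C=O)cc1OC | starting material
3 | racemic 3-hydroxy-1-(2-hydroxy-3,4-dimethoxyphenyl)-3-(3,4-dimethoxyphenyl)propan-1-one (aldol adduct, not isolated) | COc1ccc(C(O)CC(=O)c2ccc(OC)c(OC)c2O)cc1OC | intermediate
4 | (E)-1-(2-hydroxy-3,4-dimethoxyphenyl)-3-(3,4-dimethoxyphenyl)prop-2-en-1-one | COc1ccc(/C=C/C(=O)c2ccc(OC)c(OC)c2O)cc1OC | intermediate
5 | racemic 2-(3,4-dimethoxyphenyl)-7,8-dimethoxychroman-4-one (flavanone, not isolated) | COc1ccc(C2CC(=O)c3ccc(OC)c(OC)c3O2)cc1OC | intermediate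
6 | 2-(3,4-dimethoxyphenyl)-7,8-dimethoxy-4H-chromen-4-one | COc1ccc(-c2cc(=O)c3ccc(OC)c(OC)c3o2)cc1OC | intermediate
7 | 2-(3,4-dimethoxyphenyl)-5,7,8-trimethoxy-4H-chromen-4-one (isosinensetin) | COc1ccc(-c2cc(=O)c3c(OC)cc(OC)c(OC)c3o2)cc1OC | target

**Totals**
Total step count: 3. Longest linear sequence: 3 steps (1 and 2 are both bought and meet in step 1).

**Steps most likely to fail**

Step 3 (highest risk; the proposed new step). The carbonyl group is a weak ligand and methanol may compete for the metal. C–OAc elimination could give the 5-acetate instead. Methanol may be oxidised and use up the oxidant, and the 5-methoxy product may chelate and slow the catalyst. The fallback uses known chemistry and sets out from 6. The established ruthenium-catalysed C5–H hydroxylation of flavones ([RuCl2(p-cymene)]2 cat., PhI(OCOCF3)2, CF3CO2H/(CF3CO)2O, 80 °C) gives 2-(3,4-dimethoxyphenyl)-7,8-dimethoxy-4-oxo-4H-chromen-5-yl trifluoroacetate F3. Aqueous work-up hydrolyses it to 2-(3,4-dimethoxyphenyl)-5-hydroxy-7,8-dimethoxy-4H-chromen-4-one F4. O-Methylation of the chelated phenol (MeI, K2CO3, DMF, 60 °C) then comes back to the route at 7.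

Step 2. The electron-rich rings may be iodinated, or dehydrogenation may stall at the flavanone. The fallback sets out from 4 and separates ring closure from oxidation. NaOAc in refluxing EtOH isomerises 4 to flavanone 5, which is now isolated. DDQ in refluxing dioxane dehydrogenates 5 by hydride abstraction and comes back to the route at 6. This fallback makes no compound outside the list (F0).

Step 1. Condensation with the electron-rich aldehyde may be slow, 2 may be lost to Cannizzaro disproportionation, and some product may cyclise early to 5. The fallback sets out from 1 and replaces the aldol logic by a Baker–Venkataraman sequence. Acylation with 3,4-dimethoxybenzoyl chloride in pyridine gives 6-acetyl-2,3-dimethoxyphenyl 3,4-dimethoxybenzoate F1. KOH in pyridine at 50 °C moves the acyl group to carbon and gives 1-(2-hydroxy-3,4-dimethoxyphenyl)-3-(3,4-dimethoxyphenyl)propane-1,3-dione F2. Cyclodehydration (cat. H2SO4, AcOH, 100 °C) closes ring C and comes back to the route at 6, bypassing 4.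

**Further compounds**
F1 | step 1 | 6-acetyl-2,3-dimethoxyphenyl 3,4-dimethoxybenzoate | CC(=O)c1ccc(OC)c(OC)c1OC(=O)c1ccc(OC)c(OC)c1
F2 | step 1 | 1-(2-hydroxy-3,4-dimethoxyphenyl)-3-(3,4-dimethoxyphenyl)propane-1,3-dione | COc1ccc(C(=O)CC(=O)c2ccc(OC)c(OC)c2O)cc1OC
F0 | step 2 | none | none
F3 | step 3 | 2-(3,4-dimethoxyphenyl)-7,8-dimethoxy-4-oxo-4H-chromen-5-yl trifluoroacetate | COc1ccc(-c2cc(=O)c3c(OC(=O)C(F)(F)F)cc(OC)c(OC)c3o2)cc1OC
F4 | step 3 | 2-(3,4-dimethoxyphenyl)-5-hydroxy-7,8-dimethoxy-4H-chromen-4-one | COc1ccc(-c2cc(=O)c3c(O)cc(OC)c(OC)c3o2)cc1OC
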